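No target can stand in this flask beyond the gas that has crossed into solution: each target carries one dissolved gas.

substrate 13 mM; gas phase 2.3 mM (held); time 1.5 h

    gas phase ⇌ dissolved gas, rate k1*(csat - [dissolved gas]) (k1 = 7.3 × 10⁻⁴ s⁻¹, csat = 2.3 mM)
    substrate + dissolved gas ⇌ target (K2 = 21000 L mol⁻¹, k2 = 1.7 L mol⁻¹ s⁻¹)
    dissolved gas + target → over-reacted product (k3 = 0.30 L mol⁻¹ s⁻¹)
    dissolved gas + target → over-reaction product (k4 = 0.080 L mol⁻¹ s⁻¹)
    substrate ⇌ dormant form (K5 = 0.91, k5 = 7.8 × 10⁻⁴ s⁻¹)

- at the start none of the gas is dissolved
- run time (flask): 1.5 h

* how much target there is at 1.5 h, in percent of the substrate charged
* concentration of dissolved gas in solution at 1.5 h, in percent of saturation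

The transfer coefficient times the saturation concentration times the time, divided by the substrate charged, gives 0.697, the gas allowance: the most gas that could arrive by the asked time, per substrate charged, into a solution kept empty. That is a ceiling on target, not an estimate of it.

Turn the question round and ask what over-reaction would need to win. The symmetric case is the zero of the scale: the charge stands in equal parts as target, at one gas each, and as the two products of over-reaction, at two gases each. With no substrate left, that costs 1.50 gas per substrate. The allowance of this flask stands below this mark, so this flask cannot reach that even state by the reading, and the estimate has to come from the race for dissolved gas. Substrate and dormant form relax into each other faster than the run lasts, so about 0.524 of the unreacted pool is reckoned as free substrate. Target then competes with free substrate for dissolved gas at the ratio 0.427. With the pool fallen to a given fraction, target as a share of the charge is that fraction raised to the ratio, less the fraction, divided by one less the ratio. A trial with the pool half spent gives 42.6 % of target. It needs 0.574 gas per substrate, less than the allowance; since the allowance is a ceiling, this trial is kept as a rough estimate.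

The forecast gave 41 % and 11.7 %, reasoning that “dissolved gas sits in quasi-steady state”. The flask gives 40.7 % of target, and dissolved gas at 11.5 % of saturation.

Target survives in this flask in part because the transfer resistance rations the gas, acting together with the early hour of the reading. With that resistance taken away, target at 1.5 h falls from 40.7 % to 2.47 %, and with the resistance kept but the reading moved to 15.0 h, target stands at 0 %. The neighbour charged with 3.2 mM of substrate has an allowance of 2.83, past the even mark, and it ends with more over-reacted product than target, at 47.4 % against 29.5 %.

(All constants are invented; the run is a simulation.)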